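## Retrosynthetic overview

1. The target is numbered as a 2H-chromen-5(4aH)-one (O1, C2, C3, C4, C4a, C5–C8, C8a). The 2H-pyran ring is closed last (O1–C8a) by displacement of a C8a methoxy group by the tertiary hydroxyl of a (Z)-3-hydroxy-3-methylbutenyl arm on C4a; that arm (C4, C3, C2) is grown from a one-carbon handle on C4a.
2. The handle (C4) and the oxygen on C7 are tied together as the O–C(=O) bridge of a 2-oxabicyclo[2.2.2]octenone, the CO2-retaining [4+2] adduct of a 2-pyrone; C8a arrives as a dimethyl ketal.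
3. Key disconnection: C7–C8 and C8a–C4a, by an enantioselective inverse-electron-demand Diels–Alder reaction. The diene is 4-methoxy-5-isovaleryl-3-prenyl-2-pyrone (C4a, C5, C6, C7, plus C4 and the C7 oxygen); the dienophile is the ketene dimethyl acetal of 5-methylhex-4-enoic acid (C8a and C8 with its prenyl group).
4. Enabling feature: the quaternary C4a carries a one-carbon-linked sp2 carbon (C4) and sits 1,4 across the carbocycle from the oxygenated C7, so C4 and O–C7 map onto the lactone of a pyrone. The C6 isovaleryl group of the target makes that pyrone electron-poor and gives it a second binding site for a chiral Lewis acid.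
5. Ring order: 2-pyrone (steps 1–4) → carbocycle, formed as the bridged lactone by dearomatising the pyrone (step 7) → bridge opened (steps 8–9) → 2H-pyran ring (step 14).

Key step: step 7

Remark: enol tautomers are drawn as in the target SMILES; compounds 14–20 are carried as mixtures at the stereocentres that step 11 erases (the ring CH bearing the second prenyl group, the lactol carbon, the side-chain carbinol), and only the quaternary carbon and the ring carbinol carbon tied to it are defined.

## Route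

Step 1
Reactants: 1 methyl acetoacetate; 2 1-bromo-3-methylbut-2-ene (prenyl bromide)
Product: 3 methyl 2-acetyl-5-methylhex-4-enoate (racemic)
Conditions: K2CO3, acetone, reflux
Reagents that add atoms: none
Why: acetoacetic ester C-alkylation, SN2 at the primary allylic carbon, should give the linear prenyl derivative; the stereocentre is lost again in step 3.

Step 2
Reactants: 3 methyl 2-acetyl-5-methylhex-4-enoate; 4 methyl 3-methylbutanoate
Product: 5 methyl 7-methyl-2-(3-methylbut-2-en-1-yl)-3,5-dioxooctanoate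
Conditions: NaH, THF, 0 °C; n-BuLi, 0 °C; then 4, −78 → 0 °C; aq. HCl (pH 4), 0 °C
Reagents that add atoms: none
Why: double deprotonation of the β-keto ester and Claisen γ-acylation at the terminal methyl carbon by the ester should give the 3,5-diketo ester.

Step 3
Reactants: 5 methyl 7-methyl-2-(3-methylbut-2-en-1-yl)-3,5-dioxooctanoate
Product: 7 4-hydroxy-5-(3-methylbutanoyl)-3-(3-methylbut-2-en-1-yl)-2H-pyran-2-one, via aminomethylene diketo ester 6 (not isolated)
Conditions: Me2NCH(OMe)2, PhMe, 50 °C; then AcOH–H2O (4:1), 60 °C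
Reagents that add atoms: N,N-dimethylformamide dimethyl acetal, COC(OC)N(C)C; water, O
Why: aminomethylenation of the most acidic CH2 (between the two ketones), hydrolysis to the hydroxymethylene compound and lactonisation of its enol hydroxyl onto the ester should give the aromatic 6-unsubstituted 5-acyl-4-hydroxy-2-pyrone.

Step 4
Reactants: 7 4-hydroxy-5-(3-methylbutanoyl)-3-(3-methylbut-2-en-1-yl)-2H-pyran-2-one
Product: 8 4-methoxy-5-(3-methylbutanoyl)-3-(3-methylbut-2-en-1-yl)-2H-pyran-2-one
Conditions: Me2SO4, K2CO3, acetone, rt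
Reagents that add atoms: dimethyl sulfate, COS(=O)(=O)OC
Why: O-methylation of the vinylogous acid (4-hydroxy-2-pyrones give 4-methoxy-2-pyrones under these conditions) removes the acidic proton that would destroy the ketene acetal.

Step 5
Reactants: 9 5-bromo-2-methylpent-2-ene; 10 tetramethyl orthocarbonate
Product: 12 6,6,6-trimethoxy-2-methylhex-2-ene, via (4-methylpent-3-en-1-yl)magnesium bromide 11 (not isolated)
Conditions: Mg, THF, rt; then C(OMe)4, reflux
Reagents that add atoms: none
Why: Grignard formation and displacement of one methoxide from the orthocarbonate (ortho ester synthesis) should give the ortho ester without exposing the trisubstituted alkene to acid.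

Step 6
Reactants: 12 6,6,6-trimethoxy-2-methylhex-2-ene
Product: 13 1,1-dimethoxy-5-methylhexa-1,4-diene
Conditions: TMSOTf, i-Pr2NEt, CH2Cl2, −20 °C → rt; distilled from the amine salt
Reagents that add atoms: none
Why: silyl-triflate ionisation of the ortho ester to a dialkoxycarbenium ion and deprotonation by the hindered amine (the acetal-to-enol-ether elimination applied to an ortho ester) should give the ketene dimethyl acetal.

Step 7
Reactants: 8 4-methoxy-5-(3-methylbutanoyl)-3-(3-methylbut-2-en-1-yl)-2H-pyran-2-one; 13 1,1-dimethoxy-5-methylhexa-1,4-diene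
Product: 14 (1R,4R)-5,8,8-trimethoxy-6-(3-methylbutanoyl)-4,7-bis(3-methylbut-2-en-1-yl)-2-oxabicyclo[2.2.2]oct-5-en-3-one
Conditions: Cu(OTf)2 (10 mol %), the appropriate enantiomer of C2-symmetric 2,2'-(propane-2,2-diyl)bis(4-tert-butyl-4,5-dihydro-1,3-oxazole) (11 mol %), 4 Å MS, CH2Cl2, −40 → 0 °C; 13 (2 equiv)
Reagents that add atoms: none
Why: Proposed new method: an inverse-electron-demand Diels–Alder reaction in which the pyrone is held on the chiral divalent copper Lewis acid through its acyl oxygen and its methoxy oxygen; the nucleophilic CH terminus of the ketene acetal attacks pyrone C6 (the acyl-activated position next to the ring oxygen) and pyrone C3 then closes onto the developing dialkoxycarbenium carbon in an asynchronous, suprafacial [4+2]. The closest known reactions are the thermal cycloadditions of 5-carboalkoxy-2-pyrones (coumalates) with ketene acetals and the chiral-Lewis-acid-catalysed cycloadditions of 3-carboalkoxy-2-pyrones with vinyl ethers. The carbocycle is closed by this intermolecular cycloaddition (bonds C7–C8 and C8a–C4a of the target) and is held as a bicyclo[2.2.2]octene by the lactone bridge. The quaternary stereocentre (future C4a) is set by the face of the flat pyrone left open by the tert-butyl groups of the ligand; the other bridgehead follows from it, and the prenyl-bearing CH (endo or exo) is erased in step 11. The step needs regioselectivity (given by the polarisation of both partners), carbocyclic instead of hetero-Diels–Alder closure (the chelate holds the acyl C=O turned away from C6) and retention of CO2 (low temperature). The ligand enantiomer that gives the required sense of induction would be chosen by trial.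

Step 8
Reactants: 14 (1R,4R)-5,8,8-trimethoxy-6-(3-methylbutanoyl)-4,7-bis(3-methylbut-2-en-1-yl)-2-oxabicyclo[2.2.2]oct-5-en-3-one
Product: 15 (1R,4S)-6-(1-hydroxy-3-methylbutyl)-5,8,8-trimethoxy-4,7-bis(3-methylbut-2-en-1-yl)-2-oxabicyclo[2.2.2]oct-5-en-3-ol
Conditions: i-Bu2AlH (3.5 equiv), CH2Cl2, −78 °C; aq. KNaC4H4O6
Reagents that add atoms: none
Why: hydride reduction should stop at the lactol (stable aluminium hemiacetal at −78 °C) and deliberately also takes the vinylogous-ester ketone to the carbinol, which step 11 re-oxidises; the new lactol and carbinol centres are uncontrolled and are erased later, and the acid-labile β-methoxy allylic alcohols are handled under buffered conditions.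

Step 9
Reactants: 15 (1R,4S)-6-(1-hydroxy-3-methylbutyl)-5,8,8-trimethoxy-4,7-bis(3-methylbut-2-en-1-yl)-2-oxabicyclo[2.2.2]oct-5-en-3-ol
Product: 17 (1R,4R)-4-ethynyl-2-(1-hydroxy-3-methylbutyl)-3,5,5-trimethoxy-4,6-bis(3-methylbut-2-en-1-yl)cyclohex-2-en-1-ol, via ring-opened hydroxy aldehyde 16 (not isolated)
Conditions: dimethyl (1-diazo-2-oxopropyl)phosphonate, K2CO3, MeOH, 0 °C → rt
Reagents that add atoms: dimethyl (1-diazo-2-oxopropyl)phosphonate, CC(=O)C(=[N+]=[N-])P(=O)(OC)OC
Why: Ohira–Bestmann (Seyferth–Gilbert) homologation of the lactol through its open aldehyde form should give the terminal alkyne; the aldehyde sits on the quaternary carbon, so nothing can epimerise.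

Step 10
Reactants: 17 (1R,4R)-4-ethynyl-2-(1-hydroxy-3-methylbutyl)-3,5,5-trimethoxy-4,6-bis(3-methylbut-2-en-1-yl)cyclohex-2-en-1-ol; 18 acetone
Product: 19 (1R,4R)-2-(1-hydroxy-3-methylbutyl)-4-(3-hydroxy-3-methylbut-1-yn-1-yl)-3,5,5-trimethoxy-4,6-bis(3-methylbut-2-en-1-yl)cyclohex-2-en-1-ol
Conditions: n-BuLi (3.3 equiv), THF, −78 °C; acetone, −78 → 0 °C; H2O
Reagents that add atoms: none
Why: after deprotonation of the two hydroxyls, the lithium acetylide adds to acetone (1,2-addition) to give the tertiary propargylic alcohol; enol ether, ketal and prenyl groups are inert to the base.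

Step 11
Reactants: 19 (1R,4R)-2-(1-hydroxy-3-methylbutyl)-4-(3-hydroxy-3-methylbut-1-yn-1-yl)-3,5,5-trimethoxy-4,6-bis(3-methylbut-2-en-1-yl)cyclohex-2-en-1-ol
Product: 21 (4S)-4-(3-hydroxy-3-methylbut-1-yn-1-yl)-3,5-dimethoxy-2-(3-methylbutanoyl)-4,6-bis(3-methylbut-2-en-1-yl)cyclohexa-2,5-dien-1-one, via β-keto ketal 20 (not isolated)
Conditions: Dess–Martin periodinane (3 equiv), pyridine, CH2Cl2, 0 °C → rt; then DBU, rt
Reagents that add atoms: none
Why: Dess–Martin oxidation of both secondary allylic alcohols (the tertiary one is untouched) followed by E1cB loss of methanol from the β-keto ketal should give the cross-conjugated dienone and removes every stereocentre except the quaternary one.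

Step 12
Reactants: 21 (4S)-4-(3-hydroxy-3-methylbut-1-yn-1-yl)-3,5-dimethoxy-2-(3-methylbutanoyl)-4,6-bis(3-methylbut-2-en-1-yl)cyclohexa-2,5-dien-1-one
Product: 22 (6S)-3-hydroxy-6-(3-hydroxy-3-methylbut-1-yn-1-yl)-5-methoxy-2-(3-methylbutanoyl)-4,6-bis(3-methylbut-2-en-1-yl)cyclohexa-2,4-dien-1-one
Conditions: LiOH, THF–H2O, 0 °C; then 1 M HCl to pH 3
Reagents that add atoms: lithium hydroxide, [Li+].[OH-]
Why: addition–elimination hydrolysis of a vinylogous ester: hydroxide should attack the methoxy-bearing carbon that is activated by both the ring ketone and the isovaleryl group and give the β-triketone, while the singly activated methoxy next to the prenyl-bearing carbon stays.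

Step 13
Reactants: 22 (6S)-3-hydroxy-6-(3-hydroxy-3-methylbut-1-yn-1-yl)-5-methoxy-2-(3-methylbutanoyl)-4,6-bis(3-methylbut-2-en-1-yl)cyclohexa-2,4-dien-1-one
Product: 23 (6S)-3-hydroxy-6-[(1Z)-3-hydroxy-3-methylbut-1-en-1-yl]-5-methoxy-2-(3-methylbutanoyl)-4,6-bis(3-methylbut-2-en-1-yl)cyclohexa-2,4-dien-1-one
Conditions: H2 (1 atm), Pd/CaCO3–Pb(OAc)2 (Lindlar catalyst), quinoline, EtOAc, rt
Reagents that add atoms: none
Why: Lindlar semi-hydrogenation, syn addition of H2 to the alkyne, should give the (Z)-alkene; the trisubstituted prenyl olefins and the dienone are not reduced.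

Step 14
Reactants: 23 (6S)-3-hydroxy-6-[(1Z)-3-hydroxy-3-methylbut-1-en-1-yl]-5-methoxy-2-(3-methylbutanoyl)-4,6-bis(3-methylbut-2-en-1-yl)cyclohexa-2,4-dien-1-one
Product: 24 (4aS)-7-hydroxy-2,2-dimethyl-6-(3-methylbutanoyl)-4a,8-bis(3-methylbut-2-en-1-yl)-2H-chromen-5(4aH)-one
Conditions: PPTS (10 mol %), PhMe, 5 Å MS, 40 °C
Reagents that add atoms: none
Why: acid-catalysed intramolecular vinylogous transesterification: the cis-held tertiary hydroxyl adds 6-exo to the methoxy-bearing enol-ether carbon and methanol is lost; this is the only ring oxygen position with a leaving group, the others being locked in the chelated β-triketone, and the quaternary stereocentre is not touched.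

## Compound list

1 | methyl acetoacetate | CC(=O)CC(=O)OC | starting material
2 | 1-bromo-3-methylbut-2-ene | CC(C)=CCBr | starting material
3 | methyl 2-acetyl-5-methylhex-4-enoate (racemic) | CC(=O)C(CC=C(C)C)C(=O)OC | intermediate
4 | methyl 3-methylbutanoate | CC(C)CC(=O)OC | starting material
5 | methyl 7-methyl-2-(3-methylbut-2-en-1-yl)-3,5-dioxooctanoate (racemic) | COC(=O)C(CC=C(C)C)C(=O)CC(=O)CC(C)C | intermediate
6 | methyl 4-[(dimethylamino)methylidene]-7-methyl-2-(3-methylbut-2-en-1-yl)-3,5-dioxooctanoate (not isolated) | COC(=O)C(CC=C(C)C)C(=O)C(=CN(C)C)C(=O)CC(C)C | intermediate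
7 | 4-hydroxy-5-(3-methylbutanoyl)-3-(3-methylbut-2-en-1-yl)-2H-pyran-2-one | O=C1OC=C(C(=O)CC(C)C)C(O)=C1CC=C(C)C | intermediate
8 | 4-methoxy-5-(3-methylbutanoyl)-3-(3-methylbut-2-en-1-yl)-2H-pyran-2-one | O=C1OC=C(C(=O)CC(C)C)C(OC)=C1CC=C(C)C | intermediate
9 | 5-bromo-2-methylpent-2-ene | CC(C)=CCCBr | starting material
10 | tetramethyl orthocarbonate | COC(OC)(OC)OC | starting material
11 | (4-methylpent-3-en-1-yl)magnesium bromide (not isolated) | CC(C)=CCC[Mg]Br | intermediate
12 | 6,6,6-trimethoxy-2-methylhex-2-ene | COC(OC)(OC)CCC=C(C)C | intermediate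
13 | 1,1-dimethoxy-5-methylhexa-1,4-diene | COC(OC)=CCC=C(C)C | intermediate
14 | (1R,4R)-5,8,8-trimethoxy-6-(3-methylbutanoyl)-4,7-bis(3-methylbut-2-en-1-yl)-2-oxabicyclo[2.2.2]oct-5-en-3-one (C7 epimers) | O=C1O[C@H]2C(C(=O)CC(C)C)=C(OC)[C@]1(CC=C(C)C)C(OC)(OC)C2CC=C(C)C | intermediate
15 | (1R,4S)-6-(1-hydroxy-3-methylbutyl)-5,8,8-trimethoxy-4,7-bis(3-methylbut-2-en-1-yl)-2-oxabicyclo[2.2.2]oct-5-en-3-ol (epimers at C3, C7 and the carbinol carbon) | OC1O[C@H]2C(C(O)CC(C)C)=C(OC)[C@]1(CC=C(C)C)C(OC)(OC)C2CC=C(C)C | intermediate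
16 | (1S,4R)-4-hydroxy-3-(1-hydroxy-3-methylbutyl)-2,6,6-trimethoxy-1,5-bis(3-methylbut-2-en-1-yl)cyclohex-2-ene-1-carbaldehyde (not isolated) | O=C[C@]1(CC=C(C)C)C(OC)=C(C(O)CC(C)C)[C@H](O)C(CC=C(C)C)C1(OC)OC | intermediate
17 | (1R,4R)-4-ethynyl-2-(1-hydroxy-3-methylbutyl)-3,5,5-trimethoxy-4,6-bis(3-methylbut-2-en-1-yl)cyclohex-2-en-1-ol (epimers at C6 and the carbinol carbon) | C#C[C@]1(CC=C(C)C)C(OC)=C(C(O)CC(C)C)[C@H](O)C(CC=C(C)C)C1(OC)OC | intermediate
18 | acetone | CC(C)=O | starting material
19 | (1R,4R)-2-(1-hydroxy-3-methylbutyl)-4-(3-hydroxy-3-methylbut-1-yn-1-yl)-3,5,5-trimethoxy-4,6-bis(3-methylbut-2-en-1-yl)cyclohex-2-en-1-ol (epimers at C6 and the carbinol carbon) | CC(C)(O)C#C[C@]1(CC=C(C)C)C(OC)=C(C(O)CC(C)C)[C@H](O)C(CC=C(C)C)C1(OC)OC | intermediate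
20 | (4R)-4-(3-hydroxy-3-methylbut-1-yn-1-yl)-3,5,5-trimethoxy-2-(3-methylbutanoyl)-4,6-bis(3-methylbut-2-en-1-yl)cyclohex-2-en-1-one (C6 epimers, not isolated) | CC(C)(O)C#C[C@]1(CC=C(C)C)C(OC)=C(C(=O)CC(C)C)C(=O)C(CC=C(C)C)C1(OC)OC | intermediate
21 | (4S)-4-(3-hydroxy-3-methylbut-1-yn-1-yl)-3,5-dimethoxy-2-(3-methylbutanoyl)-4,6-bis(3-methylbut-2-en-1-yl)cyclohexa-2,5-dien-1-one | CC(C)(O)C#C[C@]1(CC=C(C)C)C(OC)=C(C(=O)CC(C)C)C(=O)C(CC=C(C)C)=C1OC | intermediate
22 | (6S)-3-hydroxy-6-(3-hydroxy-3-methylbut-1-yn-1-yl)-5-methoxy-2-(3-methylbutanoyl)-4,6-bis(3-methylbut-2-en-1-yl)cyclohexa-2,4-dien-1-one | CC(C)(O)C#C[C@]1(CC=C(C)C)C(=O)C(C(=O)CC(C)C)=C(O)C(CC=C(C)C)=C1OC | intermediate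
23 | (6S)-3-hydroxy-6-[(1Z)-3-hydroxy-3-methylbut-1-en-1-yl]-5-methoxy-2-(3-methylbutanoyl)-4,6-bis(3-methylbut-2-en-1-yl)cyclohexa-2,4-dien-1-one | CC(C)(O)/C=C\[C@]1(CC=C(C)C)C(=O)C(C(=O)CC(C)C)=C(O)C(CC=C(C)C)=C1OC | intermediate
24 | (4aS)-7-hydroxy-2,2-dimethyl-6-(3-methylbutanoyl)-4a,8-bis(3-methylbut-2-en-1-yl)-2H-chromen-5(4aH)-one | CC(C)=CCC1=C2OC(C)(C)C=C[C@]2(CC=C(C)C)C(=O)C(C(=O)CC(C)C)=C1O | target

## Step count and risks

Total: 14 steps (steps 5 and 6 make the dienophile). Longest linear sequence: 12 steps (1–4, then 7–14).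

**Step 7 (Proposed new method).** What may go wrong: the pyrone may bind the copper through one oxygen only, giving poor facial discrimination; the zwitterionic intermediate may close through the acyl oxygen (hetero-Diels–Alder); or the adduct may undergo cycloreversion with loss of CO2. The fallback replaces catalyst control by a chiral auxiliary and uses known thermal chemistry; it sets out from 12 and 8 and returns at 14. Ortho ester 12 is exchanged with (2R,3R)-butane-2,3-diol (PPTS, PhMe, removal of MeOH) to the cyclic ortho ester (4R,5R)-2-methoxy-4,5-dimethyl-2-(4-methylpent-3-en-1-yl)-1,3-dioxolane F1. TMSOTf and i-Pr2NEt should convert this into the C2-symmetric ketene acetal (4R,5R)-4,5-dimethyl-2-(4-methylpent-3-en-1-ylidene)-1,3-dioxolane F2. Uncatalysed cycloaddition of F2 with 8 (PhMe, 60 °C, as for coumalates) should give diastereomeric spiro-ketal adducts, from which the required isomer (1R,4R,4'R,5'R)-5-methoxy-4',5'-dimethyl-6-(3-methylbutanoyl)-4,7-bis(3-methylbut-2-en-1-yl)spiro[2-oxabicyclo[2.2.2]oct-5-ene-8,2'-[1,3]dioxolan]-3-one F3 is separated by chromatography. Ketal exchange (MeOH, HC(OMe)3, PPTS) then gives 14 and releases the diol.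

**Step 14.** What may go wrong: slow addition of the hindered tertiary alcohol, ionisation of the tertiary allylic alcohol with loss of water to a diene, or closure onto the C5 carbonyl instead of C8a. The fallback reverses the polarity of the ring closure; it sets out from 22 and returns at 24. SN2 demethylation of the remaining enol ether (LiCl, DMF, 60 °C) should give (6S)-3,5-dihydroxy-6-(3-hydroxy-3-methylbut-1-yn-1-yl)-2-(3-methylbutanoyl)-4,6-bis(3-methylbut-2-en-1-yl)cyclohexa-2,4-dien-1-one F4. Lindlar semi-hydrogenation should give the (Z)-alkenol (6S)-3,5-dihydroxy-6-[(1Z)-3-hydroxy-3-methylbut-1-en-1-yl]-2-(3-methylbutanoyl)-4,6-bis(3-methylbut-2-en-1-yl)cyclohexa-2,4-dien-1-one F5. Mild acid (PPTS, CH2Cl2, rt) then ionises the tertiary allylic alcohol, and the free enol oxygen on C8a, the one not held in the hydrogen bond to the acyl group, captures the cis-allyl cation as in known 2,2-dimethylchromene closures, giving 24.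

**Step 3.** What may go wrong: lactonisation through the enol oxygen of the isovaleryl ketone instead of the hydroxymethylene oxygen (which would put the isobutyl group on the ring), or pyrone formation from 5 before the aminomethylenation. The fallback changes which bond closes the ring; it sets out from 6 (isolated after the first half of step 3) and returns at 7. Selective cleavage of the methyl ester (Me3SnOH, ClCH2CH2Cl, 60 °C) should give 4-[(dimethylamino)methylidene]-7-methyl-2-(3-methylbut-2-en-1-yl)-3,5-dioxooctanoic acid F6. Its carboxyl oxygen adds to the aminomethylene carbon and dimethylamine is expelled (AcOH cat., rt), so the ring oxygen can only end next to the CH carbon, giving 7.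

Further compounds
F1 | step 7 | (4R,5R)-2-methoxy-4,5-dimethyl-2-(4-methylpent-3-en-1-yl)-1,3-dioxolane | COC1(CCC=C(C)C)O[C@H](C)[C@@H](C)O1
F2 | step 7 | (4R,5R)-4,5-dimethyl-2-(4-methylpent-3-en-1-ylidene)-1,3-dioxolane | CC(C)=CCC=C1O[C@H](C)[C@@H](C)O1
F3 | step 7 | (1R,4R,4'R,5'R)-5-methoxy-4',5'-dimethyl-6-(3-methylbutanoyl)-4,7-bis(3-methylbut-2-en-1-yl)spiro[2-oxabicyclo[2.2.2]oct-5-ene-8,2'-[1,3]dioxolan]-3-one | O=C1O[C@H]2C(C(=O)CC(C)C)=C(OC)[C@]1(CC=C(C)C)C3(O[C@H](C)[C@@H](C)O3)C2CC=C(C)C
F4 | step 14 | (6S)-3,5-dihydroxy-6-(3-hydroxy-3-methylbut-1-yn-1-yl)-2-(3-methylbutanoyl)-4,6-bis(3-methylbut-2-en-1-yl)cyclohexa-2,4-dien-1-one | CC(C)(O)C#C[C@]1(CC=C(C)C)C(=O)C(C(=O)CC(C)C)=C(O)C(CC=C(C)C)=C1O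
F5 | step 14 | (6S)-3,5-dihydroxy-6-[(1Z)-3-hydroxy-3-methylbut-1-en-1-yl]-2-(3-methylbutanoyl)-4,6-bis(3-methylbut-2-en-1-yl)cyclohexa-2,4-dien-1-one | CC(C)(O)/C=C\[C@]1(CC=C(C)C)C(=O)C(C(=O)CC(C)C)=C(O)C(CC=C(C)C)=C1O
F6 | step 3 | 4-[(dimethylamino)methylidene]-7-methyl-2-(3-methylbut-2-en-1-yl)-3,5-dioxooctanoic acid | OC(=O)C(CC=C(C)C)C(=O)C(=CN(C)C)C(=O)CC(C)C
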